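**The question.** How much product stands in the theta flask at the asked time, and which remedy adds to it? I ask the readings first, before any model.

all flasks: gas 7.4 mM (held); temperature 100 °C
- theta: substrate 0.050 M; partner B 0.050 M; the very flask that is asked about, followed so far
- beta: substrate 0.10 M; partner B 0.050 M; run made earlier
- flask: substrate 0.050 M; partner B 0.0500 M; time 2.5 d

theta run (percent of the substrate charged)

| time / h | product / % | substrate / % |
|---|---|---|
| 4.00 | 9.2 | 51.2 |
| 6.00 | 11.8 | 47.6 |
| 8.00 | 10.9 | 47.1 |
| 15.0 | 11.1 | 47.0 |
| 20.0 | 15.1 | 45.5 |
| 30.0 | 13.4 | 46.8 |
| 50.0 | 13.5 | 45.5 |

beta run (percent of the substrate charged)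

| time / min | product / % | substrate / % |
|---|---|---|
| 20.0 | 0 | 90.3 |
| 40.0 | 0 | 80.0 |
| 50.0 | 0 | 77.3 |
| 80.0 | 0.1 | 72.5 |
| 90.0 | 3.5 | 69.4 |
| 120 | 1.8 | 68.7 |

(readings scatter by 1 percentage point)

- amounts and yields of product count crystals too
- given per volume of solution although it is solid: crystals
- at the start none of partner A is dissolved
- additions bring no volume worth counting
- the earlier runs were read with a standard deviation of 1 percentage point
- steps under discussion: substrate + partner B -> open intermediate; partner B + partner A -> second intermediate; open intermediate + second intermediate -> product; partner B -> decomposed reagent; crystals <-> product; gas <-> partner A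
- the earlier runs do not show what temperature does; that part of a forecast is a guess

- Wednesday's: at 2.5 d add partner B, 50.0% of the amount charged, then wait 2.5 d
- Friday's: at 2.5 d raise the temperature by 25 K, then wait 2.5 d
- Monday's: at 2.5 d add substrate, 50.0% of the amount charged, then wait 2.5 d
- Tuesday's: change nothing and wait 2.5 d more

* product, in percent of the substrate first charged, at 2.5 d
* the remedy with the largest gain of product, or "none" below 2 percentage points (Wednesday's / Friday's / Monday's / Tuesday's / none)
* product present, in percent of the substrate first charged, after Friday's
* product present, in percent of the substrate first charged, after Tuesday's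

**The ladder.** The first rung is opening. The beta flask loses 9.7 percentage points of substrate by 20.0 min. The second rung is product, which comes later. The beta flask still shows 0.1% at 80.0 min, and no partner A is dissolved at the start. The third rung is the stall. The theta flask loses 49 points of substrate by 4.00 h, but 1.6 points from 8.00 h to 50.0 h, less and within the scatter. The last rung is the asked time, 7.50 times the stall time.

**The budget.** Each unit of product takes two units of partner B, one to open substrate and one for second intermediate. So the theta charges cap product at 50.0%, and partner B is the limiting reagent. At the last theta reading, opening took 0.0272 M. Product, the small correction, took 0.00675 M more. The charge minus these two is the missing partner B, 0.0160 M, a reading with scatter. Substrate stands level in the theta flask, so I book this amount as decomposed reagent, not as free partner B.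

**My reckoning.** The last three theta readings average 14.0%, and I commit to that for the asked time. I expect no gain from waiting or from more substrate. For heat this is a guess. Wednesday's brings 0.0250 M of fresh partner B. At the old split of the theta flask that gives an estimate of 6.8 points, more than the margin of 2 points.

**The forecast.** It says 13% now, 13.5% after Friday's, 13% after Tuesday's, and Wednesday's as best, for this reason: “Fresh B meets already dissolved A and plenty of open intermediate”. Its now is lower than mine. Its gain runs from 8 to 20 points, and my estimate is 6.8 points.

**The result.** The theta flask gives 13.9%, with 0% of its partner B free at 60.0 h. The best remedy is Wednesday's, gaining 13 points, while Friday's and Tuesday's stay at 13.9% and 13.9%.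

    substrate + partner B → open intermediate (k = 0.148 M⁻¹ min⁻¹, Ea = 86.0 kJ mol⁻¹)
    partner B + partner A → second intermediate (k = 0.338 M⁻¹ min⁻¹, Ea = 56.0 kJ mol⁻¹)
    open intermediate + second intermediate → product (k = 1.61 M⁻¹ min⁻¹, Ea = 54.0 kJ mol⁻¹)
    partner B → decomposed reagent (k = 0.00322 min⁻¹, Ea = 112 kJ mol⁻¹)
    crystals ⇌ product, rate k5*(cs5 - [product]) while solid is left; crystals form when [product] > cs5 (solubility = 41.0 mM, k = 0.229 min⁻¹)
    gas ⇌ partner A, rate k6*(csat - [partner A]) (kL = 0.0184 min⁻¹)
    (constants at 100 °C)

**Second flask.** The missing partner B of 0.0160 M, a reading, is 32.0% of the theta charge. The neighbour with 0.020 M of substrate ends with 31.7% substrate and 56.9% product, so its budget leaves 0.0250 M missing. That neighbour holds 0.0250 M of decomposed reagent.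

The readings were generated by integration on assumed constants; the scatter is artificial.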